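**Retrosynthetic overview**

1. The last operations are removal of four benzyl ethers and, before that, 6-endo closure of the pyranone of the methoxyflavone unit (O1–C2 bond) from an ortho-hydroxyaryl ynone.
2. The strategy rests on ring A of the methoxyflavone unit, a benzene in which only C8 carries hydrogen (C4a carbon chain, C5–OH, C6–O-aryl, C7–OH, C8a–O1). It is built by Danheiser benzannulation: C5 to C8 come from a 4-aryloxy-3-alkoxycyclobutenone and C4a–C8a from a siloxyalkyne (new bonds C4a–C5 and C8–C8a; C5–C6 opens and re-closes).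
3. The cyclobutenone comes from benzyloxyacetylene and the ketene of an aryloxyacetic acid that already carries 5,7-di-O-benzylapigenin (chalcone route from 2',4',6'-trihydroxyacetophenone and (4-formylphenoxy)acetic acid). The C7 oxygen is therefore a benzyl ether and leaves with the others.
4. The siloxyalkyne comes from 4-ethynylanisole by formylation, ethynyl Grignard addition, silylation, and oxidation of the terminal acetylide to the ynolate with O-silylation.
5. Ring order: apigenin pyranone (step 3), cyclobutenone (step 6), benzene ring A (step 11), methoxyflavone pyranone (step 15).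

Key step: step 11

Remark: the target has no stereocentre; the stereocentres met on the way (C4 of 15, the carbinol carbon of 19 to 30, the ring carbon of 25 and 27) are racemic and are all destroyed before the end.

**Route**

Step 1
Reactants: 1 2',4',6'-trihydroxyacetophenone
Product: 2 2'-hydroxy-4',6'-bis(benzyloxy)acetophenone
Conditions: BnBr (2.1 equiv), K2CO3, DMF, rt
Reagents that add atoms: benzyl bromide BrCc1ccccc1
Why: Williamson etherification with two equivalents of benzyl bromide should spare the 2'-hydroxyl, which is hydrogen-bonded to the acetyl carbonyl and is the least nucleophilic of the three.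

Step 2
Reactants: 2 2'-hydroxy-4',6'-bis(benzyloxy)acetophenone; 3 (4-formylphenoxy)acetic acid
Product: 4 (E)-chalcone acid
Conditions: KOH (50% aq, excess), EtOH/THF, rt; then 1 M HCl
Reagents that add atoms: none
Why: Claisen–Schmidt condensation of the methyl ketone with the non-enolisable aldehyde (present as its carboxylate) should give the E-chalcone, and acidification releases the acid.

Step 3
Reactants: 4 (E)-chalcone acid
Product: 5 2-[4-(5,7-bis(benzyloxy)-4-oxo-4H-chromen-2-yl)phenoxy]acetic acid
Conditions: I2 (10 mol %), DMSO, 120 °C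
Reagents that add atoms: none
Why: Iodine-catalysed oxidative cyclisation of a 2'-hydroxychalcone in DMSO (oxa-Michael closure, then dehydrogenation with DMSO as terminal oxidant) is the standard flavone synthesis and should tolerate the benzyl ethers and the carboxylic acid.

Step 4
Reactants: 6 benzyl alcohol; 7 trichloroethylene
Product: 9 benzyl (E)-1,2-dichlorovinyl ether, via dichloroethyne 8 (not isolated)
Conditions: KH, THF, 0 °C; then Cl2C=CHCl, −50 °C → rt
Reagents that add atoms: none
Why: Potassium benzyl oxide eliminates HCl from trichloroethylene and adds anti to the dichloroethyne so formed, the known route to E-1,2-dichlorovinyl ethers.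

Step 5
Reactants: 9 benzyl (E)-1,2-dichlorovinyl ether
Product: 12 benzyloxyacetylene, via (benzyloxy)chloroethyne 10 (not isolated), via lithium (benzyloxy)acetylide 11 (not isolated)
Conditions: n-BuLi (2.3 equiv), THF, −78 → −40 °C; sat. aq NH4Cl, −78 °C; cold pentane extraction, solution used at once
Reagents that add atoms: none
Why: Deprotonation of the vinyl hydrogen with loss of LiCl gives the chloroalkyne, chlorine–lithium exchange gives the lithium alkoxyacetylide and cold protonation gives the ynol ether, which is kept below room temperature because benzyl alkynyl ethers rearrange sigmatropically on warming.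

Step 6
Reactants: 5 flavone acid; 12 benzyloxyacetylene
Product: 15 racemic 3-(benzyloxy)-4-aryloxycyclobut-2-en-1-one (aryl = 4'-position of 5,7-di-O-benzylapigenin), via acid chloride 13 (not isolated), via aryloxyketene 14 (not isolated)
Conditions: 1-chloro-N,N,2-trimethylprop-1-enylamine (1.05 equiv), CH2Cl2, 0 °C → rt; then 12 (2.5 equiv), Et3N (slow addition), CH2Cl2, 0 °C → rt; chromatography on Et3N-deactivated silica
Reagents that add atoms: none
Why: The α-chloroenamine makes the acid chloride under neutral conditions that leave the basic pyranone carbonyl alone, triethylamine gives the aryloxyketene, and its [2+2] cycloaddition with the ynol ether is regiospecific (terminal alkyne carbon to the ketene carbonyl carbon), so the 3-alkoxy-4-aryloxycyclobutenone should form as a racemate whose stereocentre is lost in step 11.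

Step 7
Reactants: 16 4-ethynylanisole
Product: 18 3-(4-methoxyphenyl)prop-2-ynal, via lithium (4-methoxyphenyl)acetylide 17 (not isolated)
Conditions: n-BuLi, THF, −40 °C; DMF, −40 °C → rt; inverse quench into 10% aq KH2PO4/MTBE, 5 °C
Reagents that add atoms: N,N-dimethylformamide CN(C)C=O
Why: Formylation of a lithium acetylide with DMF is reliable when the mixture is quenched inversely into phosphate buffer, so that the dimethylamine set free does not add to the ynal.

Step 8
Reactants: 18 3-(4-methoxyphenyl)prop-2-ynal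
Product: 19 racemic 1-(4-methoxyphenyl)penta-1,4-diyn-3-ol
Conditions: HC≡CMgBr (0.5 M in THF), THF, −20 → 0 °C; sat. aq NH4Cl
Reagents that add atoms: ethynylmagnesium bromide C#C[Mg]Br
Why: 1,2-Addition of the alkynyl Grignard reagent to the ynal should give the skipped diynol, whose new stereocentre is racemic and is oxidised away in step 14.

Step 9
Reactants: 19 racemic 1-(4-methoxyphenyl)penta-1,4-diyn-3-ol
Product: 20 racemic 3-(tert-butyldimethylsiloxy)-1-(4-methoxyphenyl)penta-1,4-diyne
Conditions: TBSCl, imidazole, CH2Cl2, 0 °C → rt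
Reagents that add atoms: tert-butyldimethylsilyl chloride CC(C)(C)[Si](C)(C)Cl
Why: Silylation of a secondary alcohol with imidazole as base avoids any strong base that could isomerise the skipped diyne.

Step 10
Reactants: 20 racemic 3-(tert-butyldimethylsiloxy)-1-(4-methoxyphenyl)penta-1,4-diyne
Product: 23 racemic 3-(tert-butyldimethylsiloxy)-5-(4-methoxyphenyl)-1-(triisopropylsiloxy)penta-1,4-diyne, via lithium acetylide 21 (not isolated), via lithium ynolate 22 (not isolated)
Conditions: LiN(SiMe3)2 (1.05 equiv), THF, −78 °C; added to t-BuOOLi (from t-BuOOH and LiN(SiMe3)2, THF, −78 °C), −78 → 0 °C; TIPSOTf, −78 → 0 °C; chromatography on silica in hexanes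
Reagents that add atoms: tert-butyl hydroperoxide CC(C)(C)OO; triisopropylsilyl trifluoromethanesulfonate CC(C)[Si](OS(=O)(=O)C(F)(F)F)(C(C)C)C(C)C
Why: The amide base should remove only the terminal alkyne hydrogen at −78 °C, lithium tert-butyl peroxide oxidises the acetylide carbon to the lithium ynolate, and the bulky silyl triflate traps the ynolate on oxygen, a known route from terminal alkynes to triisopropylsilyl ynol ethers.

Step 11
Reactants: 15 racemic 3-(benzyloxy)-4-aryloxycyclobut-2-en-1-one; 23 siloxyalkyne (1.5 equiv)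
Product: 28 ring A phenol (C5 hydroxyl; C4a racemic CH(OTBS)C≡C-C6H4-4-OMe; C8a OTIPS; C7 OBn; C6 aryloxy), via vinylketene 24 (not isolated), via vinylcyclobutenone 25 (not isolated), via dienylketene 26 (not isolated), via cyclohexadienone 27 (not isolated)
Conditions: PhMe (degassed, 0.3 M), 80 °C then 110 °C
Reagents that add atoms: none
Why: Thermal 4π electrocyclic opening of 15, with the aryloxy group turning outward, should give vinylketene 24; the nucleophilic β-carbon of siloxyalkyne 23 adds to the ketene carbonyl carbon and [2+2] closure gives 25, whose 4π opening gives dienylketene 26, which closes and tautomerises through 27 to phenol 28. The closest known reaction is the Danheiser benzannulation of cyclobutenones with triisopropylsiloxyalkynes to monosilylated resorcinols. Ring A is closed by disrotatory 6π electrocyclisation (bond C5–C6) of the dienylketene isomer that has C4a and C7 cis across C8a=C8, and because the opening of 25 is reversible the other isomer is returned until it closes. No lasting stereocentre is made: the sp3 ring carbon of 27 becomes aromatic C6 and the carbinol carbon stays racemic. The step needs one regiochemistry (C4a to C5, C8a to C8), which the polarisation of the ynol ether fixes, and one chemoselectivity, secured because the aryl alkyne of the side chain is far less electron-rich than the siloxyalkyne while the benzyl ethers and the flavone are inert at 110 °C. The product has three distinct ring oxygens (free hydroxyl at C5, silyl ether at C8a, benzyl ether at C7), which the later pyranone closure requires.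

Step 12
Reactants: 28 ring A phenol
Product: 29 C5 benzyl ether of 28
Conditions: BnBr, K2CO3, n-Bu4NI (cat.), acetone, 50 °C
Reagents that add atoms: benzyl bromide BrCc1ccccc1
Why: Williamson O-alkylation of the only free phenol under carbonate in acetone should leave the aryl triisopropylsilyl ether and the alkyl silyl ether untouched, so that C5 is capped before C8a is unmasked.

Step 13
Reactants: 29 C5 benzyl ether
Product: 30 racemic diol (C8a phenol and propargylic alcohol)
Conditions: n-Bu4NF (3 equiv), AcOH (3 equiv), THF, 0 °C → rt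
Reagents that add atoms: none
Why: Fluoride cleaves both silicon–oxygen bonds, and the acetic acid buffer keeps the phenoxide and alkoxide protonated so that the electron-rich propargylic carbinol neither rearranges nor cyclises.

Step 14
Reactants: 30 racemic diol
Product: 31 ortho-hydroxyaryl ynone
Conditions: MnO2 (activated, excess), CH2Cl2, rt
Reagents that add atoms: none
Why: Activated MnO2 oxidises benzylic propargylic alcohols selectively and should leave the single phenol (no ortho or para dihydroxy pattern) and the benzyl ethers alone.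

Step 15
Reactants: 31 ortho-hydroxyaryl ynone
Product: 33 tetra-O-benzylcryptomerin A, via enaminone 32 (not isolated)
Conditions: Et2NH (5 equiv), EtOH/THF, rt → 60 °C
Reagents that add atoms: none
Why: Conjugate addition of diethylamine gives the β-amino enone, in which the C8a hydroxyl can attack only the β-carbon, so addition–elimination should close the pyranone 6-endo without aurone formation, while the benzylated C5 oxygen cannot compete.

Step 16
Reactants: 33 tetra-O-benzylcryptomerin A
Product: 34 cryptomerin A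
Conditions: H2 (1 atm), Pd/C (10 wt %), THF/MeOH, rt
Reagents that add atoms: none
Why: Hydrogenolysis of the four aryl benzyl ethers over palladium on carbon should leave the aryl methyl ether, the diaryl ether and the two flavone C2–C3 double bonds intact if it is stopped once debenzylation is complete.

**Compound list**

1 | 2',4',6'-trihydroxyacetophenone | CC(=O)c1c(O)cc(O)cc1O | starting material
2 | 2'-hydroxy-4',6'-bis(benzyloxy)acetophenone | CC(=O)c1c(O)cc(OCc2ccccc2)cc1OCc1ccccc1 | intermediate
3 | (4-formylphenoxy)acetic acid | O=Cc1ccc(OCC(=O)O)cc1 | starting material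
4 | (E)-2-[4-[3-(2-hydroxy-4,6-bis(benzyloxy)phenyl)-3-oxoprop-1-enyl]phenoxy]acetic acid | O=C(O)COc1ccc(/C=C/C(=O)c2c(O)cc(OCc3ccccc3)cc2OCc2ccccc2)cc1 | intermediate
5 | 2-[4-(5,7-bis(benzyloxy)-4-oxo-4H-chromen-2-yl)phenoxy]acetic acid | O=C(O)COc1ccc(-c2cc(=O)c3c(OCc4ccccc4)cc(OCc4ccccc4)cc3o2)cc1 | intermediate
6 | benzyl alcohol | OCc1ccccc1 | starting material
7 | trichloroethylene | ClC=C(Cl)Cl | starting material
8 | dichloroethyne | ClC#CCl | intermediate
9 | benzyl (E)-1,2-dichlorovinyl ether | Cl/C=C(/Cl)OCc1ccccc1 | intermediate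
10 | (benzyloxy)chloroethyne | ClC#COCc1ccccc1 | intermediate
11 | lithium (benzyloxy)acetylide | [Li]C#COCc1ccccc1 | intermediate
12 | benzyloxyacetylene (benzyl ethynyl ether) | C#COCc1ccccc1 | intermediate
13 | 2-[4-(5,7-bis(benzyloxy)-4-oxo-4H-chromen-2-yl)phenoxy]acetyl chloride | O=C(Cl)COc1ccc(-c2cc(=O)c3c(OCc4ccccc4)cc(OCc4ccccc4)cc3o2)cc1 | intermediate
14 | 2-[4-(5,7-bis(benzyloxy)-4-oxo-4H-chromen-2-yl)phenoxy]ethenone (aryloxyketene) | O=C=COc1ccc(-c2cc(=O)c3c(OCc4ccccc4)cc(OCc4ccccc4)cc3o2)cc1 | intermediate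
15 | racemic 3-(benzyloxy)-4-[4-(5,7-bis(benzyloxy)-4-oxo-4H-chromen-2-yl)phenoxy]cyclobut-2-en-1-one | O=C1C=C(OCc2ccccc2)C1Oc1ccc(-c2cc(=O)c3c(OCc4ccccc4)cc(OCc4ccccc4)cc3o2)cc1 | intermediate
16 | 4-ethynylanisole | C#Cc1ccc(OC)cc1 | starting material
17 | lithium (4-methoxyphenyl)acetylide | [Li]C#Cc1ccc(OC)cc1 | intermediate
18 | 3-(4-methoxyphenyl)prop-2-ynal | O=CC#Cc1ccc(OC)cc1 | intermediate
19 | racemic 1-(4-methoxyphenyl)penta-1,4-diyn-3-ol | C#CC(O)C#Cc1ccc(OC)cc1 | intermediate
20 | racemic 3-(tert-butyldimethylsiloxy)-1-(4-methoxyphenyl)penta-1,4-diyne | C#CC(O[Si](C)(C)C(C)(C)C)C#Cc1ccc(OC)cc1 | intermediate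
21 | lithium acetylide of 20 (lithium on the terminal alkyne carbon) | [Li]C#CC(O[Si](C)(C)C(C)(C)C)C#Cc1ccc(OC)cc1 | intermediate
22 | lithium 3-(tert-butyldimethylsiloxy)-5-(4-methoxyphenyl)penta-1,4-diyn-1-olate (ynolate) | [Li+].[O-]C#CC(O[Si](C)(C)C(C)(C)C)C#Cc1ccc(OC)cc1 | intermediate
23 | racemic 3-(tert-butyldimethylsiloxy)-5-(4-methoxyphenyl)-1-(triisopropylsiloxy)penta-1,4-diyne | CC(C)[Si](C(C)C)(C(C)C)OC#CC(O[Si](C)(C)C(C)(C)C)C#Cc1ccc(OC)cc1 | intermediate
24 | 4-aryloxy-3-(benzyloxy)buta-1,3-dien-1-one, aryloxy and benzyloxy cis (vinylketene from 15) | O=C=C/C(OCc1ccccc1)=C/Oc1ccc(-c2cc(=O)c3c(OCc4ccccc4)cc(OCc4ccccc4)cc3o2)cc1 | intermediate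
25 | 4-[2-aryloxy-1-(benzyloxy)vinyl]-2-[1-(tert-butyldimethylsiloxy)-3-(4-methoxyphenyl)prop-2-ynyl]-3-(triisopropylsiloxy)cyclobut-2-en-1-one, mixture of racemic diastereomers | O=C1C(C(O[Si](C)(C)C(C)(C)C)C#Cc2ccc(OC)cc2)=C(O[Si](C(C)C)(C(C)C)C(C)C)C1/C(OCc1ccccc1)=C/Oc1ccc(-c2cc(=O)c3c(OCc4ccccc4)cc(OCc4ccccc4)cc3o2)cc1 | intermediate
26 | dienylketene from 25 (ketene carbon future C5; C4a and C7 cis across C8a=C8) | O=C=C(C(O[Si](C)(C)C(C)(C)C)C#Cc1ccc(OC)cc1)/C(O[Si](C(C)C)(C(C)C)C(C)C)=C\C(OCc1ccccc1)=C\Oc1ccc(-c2cc(=O)c3c(OCc4ccccc4)cc(OCc4ccccc4)cc3o2)cc1 | intermediate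
27 | 6-aryloxy-5-(benzyloxy)-2-[1-(tert-butyldimethylsiloxy)-3-(4-methoxyphenyl)prop-2-ynyl]-3-(triisopropylsiloxy)cyclohexa-2,4-dien-1-one, mixture of racemic diastereomers | O=C1C(C(O[Si](C)(C)C(C)(C)C)C#Cc2ccc(OC)cc2)=C(O[Si](C(C)C)(C(C)C)C(C)C)C=C(OCc2ccccc2)C1Oc1ccc(-c2cc(=O)c3c(OCc4ccccc4)cc(OCc4ccccc4)cc3o2)cc1 | intermediate
28 | racemic ring A phenol: C5–OH, C4a–CH(OTBS)C≡C(4-methoxyphenyl), C8a–OTIPS, C8–H, C7–OBn, C6–O-aryl (aryl = 4'-position of 5,7-di-O-benzylapigenin) | Oc1c(C(O[Si](C)(C)C(C)(C)C)C#Cc2ccc(OC)cc2)c(O[Si](C(C)C)(C(C)C)C(C)C)cc(OCc2ccccc2)c1Oc1ccc(-c2cc(=O)c3c(OCc4ccccc4)cc(OCc4ccccc4)cc3o2)cc1 | intermediate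
29 | racemic C5 benzyl ether of 28 | CC(C)(C)[Si](C)(C)OC(C#Cc1ccc(OC)cc1)c1c(O[Si](C(C)C)(C(C)C)C(C)C)cc(OCc2ccccc2)c(Oc2ccc(-c3cc(=O)c4c(OCc5ccccc5)cc(OCc5ccccc5)cc4o3)cc2)c1OCc1ccccc1 | intermediate
30 | racemic diol: 29 without its two silyl groups (C8a–OH and propargylic OH) | OC(C#Cc1ccc(OC)cc1)c1c(O)cc(OCc2ccccc2)c(Oc2ccc(-c3cc(=O)c4c(OCc5ccccc5)cc(OCc5ccccc5)cc4o3)cc2)c1OCc1ccccc1 | intermediate
31 | ortho-hydroxyaryl ynone: 1-[ring A aryl]-3-(4-methoxyphenyl)prop-2-yn-1-one | O=C(C#Cc1ccc(OC)cc1)c1c(O)cc(OCc2ccccc2)c(Oc2ccc(-c3cc(=O)c4c(OCc5ccccc5)cc(OCc5ccccc5)cc4o3)cc2)c1OCc1ccccc1 | intermediate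
32 | (E)-3-(diethylamino)-3-(4-methoxyphenyl)-1-[ring A aryl]prop-2-en-1-one (enaminone) | CCN(CC)/C(=C/C(=O)c1c(O)cc(OCc2ccccc2)c(Oc2ccc(-c3cc(=O)c4c(OCc5ccccc5)cc(OCc5ccccc5)cc4o3)cc2)c1OCc1ccccc1)c1ccc(OC)cc1 | intermediate
33 | tetra-O-benzylcryptomerin A: 5,7-bis(benzyloxy)-6-[4-(5,7-bis(benzyloxy)-4-oxo-4H-chromen-2-yl)phenoxy]-2-(4-methoxyphenyl)-4H-chromen-4-one | COc1ccc(-c2cc(=O)c3c(OCc4ccccc4)c(Oc4ccc(-c5cc(=O)c6c(OCc7ccccc7)cc(OCc7ccccc7)cc6o5)cc4)c(OCc4ccccc4)cc3o2)cc1 | intermediate
34 | cryptomerin A | COc1ccc(-c2cc(=O)c3c(O)c(Oc4ccc(-c5cc(=O)c6c(O)cc(O)cc6o5)cc4)c(O)cc3o2)cc1 | target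

**Step count**

Total: 16 steps. Longest linear sequence: 10 steps (steps 1, 2, 3, 6, 11 to 16; the siloxyalkyne arm, steps 7 to 16, is equally long).

**Steps most likely to fail**

Step 11. The doubly oxygenated vinylketene is a weaker electrophile than the alkyl-substituted ones usually used, so trapping by the siloxyalkyne may be slow. Ketene dimerisation, acylation of the product phenol by the ketene, or thermal silyl shift in the siloxyalkyne could then take over. The fallback drops the benzannulation and makes the diaryl ether by nucleophilic aromatic substitution. It sets out from 2. Elbs persulfate oxidation (K2S2O8, aq NaOH, then warm dilute HCl) should hydroxylate para to the phenol and give 2',5'-dihydroxy-4',6'-bis(benzyloxy)acetophenone F1. Claisen–Schmidt condensation with 4-methoxybenzaldehyde under argon gives the chalcone F2, and I2 in DMSO gives 5,7-bis(benzyloxy)-6-hydroxy-4'-methoxyflavone F3. Substitution on 4-fluorobenzaldehyde (K2CO3, DMF, 100 °C) gives the 6-(4-formylphenoxy)flavone F4. Claisen–Schmidt condensation of F4 with a second portion of 2 (KOH, EtOH/THF, rt) gives the chalcone F5, whose I2/DMSO cyclisation comes back to the route at 33.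

Step 6. Activation of a large, poorly soluble acid may be incomplete, the aryloxyketene may dimerise before it meets the ynol ether, and the vinylogous ester may hydrolyse on purification. The fallback carries a small aryl group through the benzannulation and builds the apigenin unit last. It sets out from 3, whose acid chloride and ketene are the textbook case and can be used on scale with excess ynol ether 12, to give 3-(benzyloxy)-4-(4-formylphenoxy)cyclobut-2-en-1-one F6. Benzannulation of F6 with 23 under the conditions of step 11 gives the formyl-bearing phenol F7. Benzylation gives F8, buffered fluoride gives the diol F9, MnO2 gives the ynone F10, and diethylamine closes the pyranone to the aldehyde F4. Condensation of F4 with 2 to the chalcone F5 and I2/DMSO cyclisation come back to the route at 33.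

Step 10. The amide base may also remove the doubly propargylic hydrogen, which would isomerise the skipped diyne, and oxygen transfer from the peroxide to the acetylide may stall. The fallback reaches the same ynolate by Kowalski ester homologation instead of acetylide oxidation. It sets out from 16. Acetylide 17 is added to freshly cracked ethyl glyoxylate (THF, −78 °C) to give ethyl 2-hydroxy-4-(4-methoxyphenyl)but-3-ynoate F11, which is silylated (TBSCl, imidazole) to the ester F12. F12 is added to preformed LiCHBr2 (CH2Br2, lithium tetramethylpiperidide, THF, −78 °C) and gives the dibromo enolate F13. Bromine–lithium exchange with n-BuLi and warming trigger the rearrangement, which comes back to the route at ynolate 22, silylated as in step 10 to 23.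

**Further compounds**

F1 | step 11 | 2',5'-dihydroxy-4',6'-bis(benzyloxy)acetophenone | CC(=O)c1c(O)cc(OCc2ccccc2)c(O)c1OCc1ccccc1
F2 | step 11 | (E)-1-[2,5-dihydroxy-4,6-bis(benzyloxy)phenyl]-3-(4-methoxyphenyl)prop-2-en-1-one | COc1ccc(/C=C/C(=O)c2c(O)cc(OCc3ccccc3)c(O)c2OCc2ccccc2)cc1
F3 | step 11 | 5,7-bis(benzyloxy)-6-hydroxy-2-(4-methoxyphenyl)-4H-chromen-4-one | COc1ccc(-c2cc(=O)c3c(OCc4ccccc4)c(O)c(OCc4ccccc4)cc3o2)cc1
F4 | step 11 | 4-[5,7-bis(benzyloxy)-2-(4-methoxyphenyl)-4-oxo-4H-chromen-6-yloxy]benzaldehyde | COc1ccc(-c2cc(=O)c3c(OCc4ccccc4)c(Oc4ccc(C=O)cc4)c(OCc4ccccc4)cc3o2)cc1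
F5 | step 11 | (E)-chalcone from F4 and 2 | COc1ccc(-c2cc(=O)c3c(OCc4ccccc4)c(Oc4ccc(/C=C/C(=O)c5c(O)cc(OCc6ccccc6)cc5OCc5ccccc5)cc4)c(OCc4ccccc4)cc3o2)cc1
F6 | step 6 | racemic 3-(benzyloxy)-4-(4-formylphenoxy)cyclobut-2-en-1-one | O=Cc1ccc(OC2C(=O)C=C2OCc2ccccc2)cc1
F7 | step 6 | racemic ring A phenol as 28 with 4-formylphenoxy at C6 | Oc1c(C(O[Si](C)(C)C(C)(C)C)C#Cc2ccc(OC)cc2)c(O[Si](C(C)C)(C(C)C)C(C)C)cc(OCc2ccccc2)c1Oc1ccc(C=O)cc1
F8 | step 6 | racemic C5 benzyl ether of F7 | CC(C)(C)[Si](C)(C)OC(C#Cc1ccc(OC)cc1)c1c(O[Si](C(C)C)(C(C)C)C(C)C)cc(OCc2ccccc2)c(Oc2ccc(C=O)cc2)c1OCc1ccccc1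
F9 | step 6 | racemic diol from F8 (C8a–OH and propargylic OH) | OC(C#Cc1ccc(OC)cc1)c1c(O)cc(OCc2ccccc2)c(Oc2ccc(C=O)cc2)c1OCc1ccccc1
F10 | step 6 | ortho-hydroxyaryl ynone from F9 | O=C(C#Cc1ccc(OC)cc1)c1c(O)cc(OCc2ccccc2)c(Oc2ccc(C=O)cc2)c1OCc1ccccc1
F11 | step 10 | racemic ethyl 2-hydroxy-4-(4-methoxyphenyl)but-3-ynoate | CCOC(=O)C(O)C#Cc1ccc(OC)cc1
F12 | step 10 | racemic ethyl 2-(tert-butyldimethylsiloxy)-4-(4-methoxyphenyl)but-3-ynoate | CCOC(=O)C(O[Si](C)(C)C(C)(C)C)C#Cc1ccc(OC)cc1
F13 | step 10 | lithium enolate of racemic 1,1-dibromo-3-(tert-butyldimethylsiloxy)-5-(4-methoxyphenyl)pent-4-yn-2-one | [Li+].[O-]C(=C(Br)Br)C(O[Si](C)(C)C(C)(C)C)C#Cc1ccc(OC)cc1
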